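**Retrosynthetic overview**

1. The target is reached by desilylation of a bis-silyl ether whose acrylate comes from a C-13 acetyl group (enol triflate, Pd-catalysed methoxycarbonylation).
2. Ring C is made last by a reductive decarboxylative [3+3] annulation: the C-8 carboxyl group (as a redox-active ester) gives a radical that is allylated by a 2-acylallyl acetate (C-8–C-14), and the enone so formed closes reductively onto the C-11 aldehyde (C-11–C-12). The enabling feature is that C-8 is a bridgehead of the lactone/cyclopentane bicycle (a 3-oxabicyclo[3.2.1]octan-2-one) and can carry a carboxyl group, while the formyl carbon C-11 sits on the one-carbon bridge C-9, 1,3 to C-8 and syn to the lactone, so a three-carbon unit can span the two.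
3. The cyclopentane (ring B) is closed before that by a reversible intramolecular aldol addition of a malonate-type lactone C-8–H to the C-6 aldehyde; both aldehydes (C-6, C-11) come from one double ozonolysis.
4. The spirolactone is closed by C-8–C-9 bond formation between a malonate on the C-20 oxygen and a propargyl group on C-10 (Rh-catalysed alkyne hydroalkylation).
5. Ring A comes from 4,4-dimethylcyclohexanone: asymmetric alkenyl conjugate addition (C-5), anti propargylation (quaternary C-10), hydride reduction (C-1). Ring order: A, lactone, cyclopentane B, C.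

Key step: step 14

Remark: positions are named by ent-kaurane numbering (C-1 acetoxy carbon; C-4 CMe2; C-5/C-10 ring A fusion carbons; C-6 cyclopentane carbinol; C-7 lactone C=O; C-8 quaternary carbon shared by lactone, ring B and ring C; C-9 CH between C-8 and C-10; C-11 ring C carbinol; C-12, C-14 ring C CH2; C-13 ring C CH; C-15/C-16/C-17 acrylate; C-20 lactone OCH2); the C-6 hydroxyl of the target (anti to the lactone bridge) is assumed to be the thermodynamically favoured aldol epimer.

**Route**

Step 1
Reactants: 1 4,4-dimethylcyclohexanone; 2 dimethyl carbonate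
Product: 3 methyl 5,5-dimethyl-2-oxocyclohexane-1-carboxylate
Conditions: NaH, THF, reflux; AcOH quench
Reagents that add atoms: none
Why: Crossed Claisen condensation of the ketone enolate with dimethyl carbonate is driven by deprotonation of the β-keto ester formed.

Step 2
Reactants: 3 methyl 5,5-dimethyl-2-oxocyclohexane-1-carboxylate
Product: 5 methyl 3,3-dimethyl-6-oxocyclohex-1-ene-1-carboxylate, via selenide 4 (not isolated)
Conditions: PhSeCl, pyridine, CH2Cl2, 0 °C; then 30% H2O2, 0 °C → rt
Reagents that add atoms: none
Why: α-Selenenylation of the β-keto ester and oxidation give a selenoxide whose syn-elimination can only go toward the ring CH2 group and gives the alkylidene β-keto ester.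

Step 3
Reactants: 5 methyl 3,3-dimethyl-6-oxocyclohex-1-ene-1-carboxylate; 6 (E)-prop-1-en-1-ylboronic acid
Product: 7 methyl (1S,6S)-5,5-dimethyl-2-oxo-6-[(E)-prop-1-en-1-yl]cyclohexane-1-carboxylate
Conditions: [Rh(OH)((R)-binap)]2 (3 mol % Rh), 1,4-dioxane/H2O 10:1, 40 °C
Reagents that add atoms: none
Why: Hayashi–Miyaura conjugate addition of the alkenylrhodium species to the doubly activated alkene should proceed despite the neopentylic β-carbon, and by the usual facial model for 2-cyclohexenones the (R)-BINAP complex should deliver the propenyl group to the face that gives the (S)-configured C-5 required for the target, while the ester-bearing carbon stays epimerisable.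

Step 4
Reactants: 7 methyl (1S,6S)-5,5-dimethyl-2-oxo-6-[(E)-prop-1-en-1-yl]cyclohexane-1-carboxylate; 8 3-bromoprop-1-yne
Product: 9 methyl (1R,6R)-5,5-dimethyl-2-oxo-6-[(E)-prop-1-en-1-yl]-1-(prop-2-yn-1-yl)cyclohexane-1-carboxylate
Conditions: Cs2CO3, DMF, 0 °C → rt
Reagents that add atoms: none
Why: The caesium enolate is C-alkylated anti to the adjacent propenyl group (held pseudo-axial by allylic strain with the enolate ester), which sets the quaternary C-10 with the ester (future C-20) cis and the propargyl group (future C-9) trans to the C-5 substituent.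

Step 5
Reactants: 9 methyl (1R,6R)-5,5-dimethyl-2-oxo-6-[(E)-prop-1-en-1-yl]-1-(prop-2-yn-1-yl)cyclohexane-1-carboxylate
Product: 10 (1S,2S,3R)-2-(hydroxymethyl)-4,4-dimethyl-3-[(E)-prop-1-en-1-yl]-2-(prop-2-yn-1-yl)cyclohexan-1-ol
Conditions: LiAlH4, THF, −78 → 0 °C; aqueous work-up
Reagents that add atoms: none
Why: LiAlH4 reduces ketone and ester, the ketone being attacked from the face opposite the axial ester on C-10 (or, in the alternative chair, opposite the axial propenyl group), which in both cases should give the C-1 alcohol cis to the new CH2OH group.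

Step 6
Reactants: 10 (1S,2S,3R)-2-(hydroxymethyl)-4,4-dimethyl-3-[(E)-prop-1-en-1-yl]-2-(prop-2-yn-1-yl)cyclohexan-1-ol; 11 3-(benzyloxy)-3-oxopropanoic acid
Product: 13 benzyl malonate of the C-20 alcohol with C-1 acetate (acetoxy malonate 13), via hydroxy malonate 12 (not isolated)
Conditions: DCC, DMAP (cat.), CH2Cl2, −20 °C; then Ac2O, pyridine, 0 °C → rt
Reagents that add atoms: acetic anhydride (CC(=O)OC(C)=O)
Why: Carbodiimide (Steglich) esterification takes the less hindered primary alcohol, after which the secondary C-1 alcohol is acetylated in the same flask to give the acetate that stays to the end.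

Step 7
Reactants: 13 acetoxy malonate
Product: 14 benzyl 7-acetoxy-5-ethenyl-10,10-dimethyl-3-oxo-11-[(E)-prop-1-en-1-yl]-2-oxaspiro[5.5]undecane-4-carboxylate (vinyl spirolactone)
Conditions: [Rh(cod)Cl]2 (2.5 mol %), DPEphos (6 mol %), PhCO2H (20 mol %), ClCH2CH2Cl, 80 °C
Reagents that add atoms: none
Why: Rhodium hydride isomerises the terminal alkyne to the allene and gives a π-allylrhodium species that the tethered 1,3-dicarbonyl carbon attacks at the internal terminus (six-membered ring preferred over eight), a known hydroalkylation of terminal alkynes by 1,3-dicarbonyl compounds that here closes the spirolactone and leaves a vinyl group on C-9; the configurations at C-8 and C-9 are not controlled because both centres are equilibrated in step 8.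

Step 8
Reactants: 14 vinyl spirolactone
Product: 16 tricyclic hydroxy aldehyde (ring A, ring B and lactone closed; CO2Bn on C-8, CHO on C-9 syn to the lactone bridge, OH on C-6 anti to it), via dialdehyde 15 (not isolated)
Conditions: O3, CH2Cl2, −78 °C; PPh3, → rt; then DBU (0.2 equiv), 0 °C → rt
Reagents that add atoms: ozone ([O-][O+]=O)
Why: Ozonolysis frees the C-6 and C-11 aldehydes at once, and the reversible DBU-mediated aldol addition of the malonate-type C-8–H to the C-6 aldehyde (the only aldol that gives a five-membered ring) should settle at the thermodynamic product, with the C-6 hydroxyl anti to the lactone bridge, the formyl group on C-9 epimerised through its enol to the less hindered position syn to the lactone bridge, and C-8 fixed by the tether through C-5 and C-10.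

Step 9
Reactants: 16 tricyclic hydroxy aldehyde
Product: 17 C-6 triethylsilyl ether of 16
Conditions: Et3SiOTf, 2,6-lutidine, CH2Cl2, −78 °C
Reagents that add atoms: triethylsilyl trifluoromethanesulfonate (CC[Si](CC)(CC)OS(=O)(=O)C(F)(F)F)
Why: Silylation of the only hydroxyl group blocks retro-aldol opening and β-lactone formation in the following steps.

Step 10
Reactants: 17 C-6 triethylsilyl ether
Product: 18 bridgehead carboxylic acid (CO2H on C-8)
Conditions: H2 (1 atm), Pd/C, EtOAc, rt
Reagents that add atoms: none
Why: Hydrogenolysis removes the benzyl group only, and the resulting acid is stable because decarboxylation would need a bridgehead enol.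

Step 11
Reactants: 18 bridgehead carboxylic acid
Product: 19 1,3-dioxoisoindolin-2-yl ester of 18 (redox-active ester)
Conditions: N-hydroxyphthalimide, N,N'-diisopropylcarbodiimide, DMAP (cat.), CH2Cl2, 0 °C → rt
Reagents that add atoms: N-hydroxyphthalimide (O=C1c2ccccc2C(=O)N1O)
Why: Carbodiimide coupling with N-hydroxyphthalimide gives the redox-active ester needed for reductive decarboxylation.

Step 12
Reactants: 20 but-3-en-2-one; 21 formaldehyde (37% aqueous)
Product: 22 3-(hydroxymethyl)but-3-en-2-one
Conditions: DABCO (10 mol %), THF/H2O, rt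
Reagents that add atoms: none
Why: Morita–Baylis–Hillman reaction of the enone with formaldehyde.

Step 13
Reactants: 22 3-(hydroxymethyl)but-3-en-2-one
Product: 23 2-methylidene-3-oxobutyl acetate
Conditions: Ac2O, pyridine, CH2Cl2, 0 °C
Reagents that add atoms: acetic anhydride (CC(=O)OC(C)=O)
Why: O-Acetylation gives a 2-acylallyl acetate that accepts radicals at the CH2 terminus and then loses acetate.

Step 14
Reactants: 19 redox-active ester; 23 2-methylidene-3-oxobutyl acetate
Product: 25 tetracyclic methyl ketone (target skeleton with 13-acetyl, free 11-OH, 6-OSiEt3, 1-OAc), via enone aldehyde 24 (not isolated)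
Conditions: undivided cell, Mg anode, graphite-felt cathode, n-Bu4NBF4 (0.1 M), DMF, t-BuOH (3 equiv), 23 (1.5 equiv), constant current (4.5 F/mol), 0 °C → rt; aq. NH4Cl
Reagents that add atoms: none
Why: Proposed new method: cathodic one-electron reduction of the N-acyloxyphthalimide (the most easily reduced group present) releases CO2 and the tertiary bridgehead radical at C-8, which adds to the CH2 terminus of 23; reduction of the adduct radical to the enolate and loss of acetate (net radical SN2′ allylation) gives enone 24, and only when 19 is used up does the cathode reach the potential of the enone, whose radical anion closes ring C onto the C-11 aldehyde before a second electron and a proton finish the sequence. The closest known reaction types are the reductive decarboxylative Giese addition and allylation of tertiary redox-active esters and the electroreductive or SmI2-mediated cyclization of aldehydes onto enones; their union in one electrolysis is new. Ring C closes by C-12–C-11 bond formation, 6-exo with respect to the aldehyde C=O and 6-endo with respect to the enone C=C. C-8 keeps its configuration because a bridgehead radical has only one open face; C-11 is set in a chair-like transition state with the metal-bound oxygen equatorial, anti to C-10 and away from the axial lactone carbonyl on C-8; C-13 is set by protonation of the enolate and equilibration of the acetyl group to the equatorial position, cis to the C-11 hydroxyl. The step needs the radical to add before it is reduced further (excess acceptor, carbon cathode, low current density) and needs the reduction order ester before enone before aldehyde, which the substrate has; the silyl ether on C-6 blocks retro-aldol opening by electrogenerated base.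

Step 15
Reactants: 25 tetracyclic methyl ketone
Product: 26 6,11-bis(triethylsilyl) ether of 25
Conditions: Et3SiOTf, 2,6-lutidine, CH2Cl2, −78 °C
Reagents that add atoms: triethylsilyl trifluoromethanesulfonate (CC[Si](CC)(CC)OS(=O)(=O)C(F)(F)F)
Why: The new secondary alcohol is silylated at low temperature faster than the methyl ketone is enolised, which prepares the molecule for strong base.

Step 16
Reactants: 26 bis(triethylsilyl) ether
Product: 27 enol triflate (C-13 bears C(OTf)=CH2)
Conditions: KN(SiMe3)2, THF, −78 °C; then PhNTf2
Reagents that add atoms: N-phenylbis(trifluoromethanesulfonimide) (O=S(=O)(N(c1ccccc1)S(=O)(=O)C(F)(F)F)C(F)(F)F)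
Why: KN(SiMe3)2 removes a proton from the methyl group of the ketone under kinetic control (the lactone has no α-hydrogen and the acetate is less acidic) and PhNTf2 traps the enolate on oxygen, leaving C-13 untouched.

Step 17
Reactants: 27 enol triflate
Product: 28 6,11-bis(triethylsilyl) ether of the target
Conditions: Pd(OAc)2 (5 mol %), PPh3, CO (1 atm), MeOH, Et3N, DMF, 45 °C
Reagents that add atoms: carbon monoxide ([C-]#[O+]); methanol (CO)
Why: Oxidative addition of the enol triflate to zerovalent palladium, CO insertion and methanolysis of the acylpalladium species give the 2-substituted acrylate (alkoxycarbonylation of enol triflates).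

Step 18
Reactants: 28 bis(triethylsilyl) ether of the target
Product: 29 CNP0421185.1
Conditions: HF·pyridine, THF/pyridine, 0 °C → rt
Reagents that add atoms: none
Why: Fluoride removes both triethylsilyl ethers while acetate, lactone and acrylate are stable to buffered HF.

**Compound list**

1 | 4,4-dimethylcyclohexanone | CC1(C)CCC(=O)CC1 | starting material
2 | dimethyl carbonate | COC(=O)OC | starting material
3 | methyl 5,5-dimethyl-2-oxocyclohexane-1-carboxylate | COC(=O)C1CC(C)(C)CCC1=O | intermediate
4 | methyl 5,5-dimethyl-2-oxo-1-(phenylselanyl)cyclohexane-1-carboxylate (formed in situ) | COC(=O)C1([Se]c2ccccc2)CC(C)(C)CCC1=O | intermediate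
5 | methyl 3,3-dimethyl-6-oxocyclohex-1-ene-1-carboxylate | COC(=O)C1=CC(C)(C)CCC1=O | intermediate
6 | (E)-prop-1-en-1-ylboronic acid | C/C=C/B(O)O | starting material
7 | methyl (1S,6S)-5,5-dimethyl-2-oxo-6-[(E)-prop-1-en-1-yl]cyclohexane-1-carboxylate (ester trans to propenyl; ester-bearing carbon epimerisable) | COC(=O)[C@@H]1C(=O)CCC(C)(C)[C@H]1/C=C/C | intermediate
8 | 3-bromoprop-1-yne | BrCC#C | starting material
9 | methyl (1R,6R)-5,5-dimethyl-2-oxo-6-[(E)-prop-1-en-1-yl]-1-(prop-2-yn-1-yl)cyclohexane-1-carboxylate (propargyl trans to propenyl) | COC(=O)[C@@]1(CC#C)C(=O)CCC(C)(C)[C@H]1/C=C/C | intermediate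
10 | (1S,2S,3R)-2-(hydroxymethyl)-4,4-dimethyl-3-[(E)-prop-1-en-1-yl]-2-(prop-2-yn-1-yl)cyclohexan-1-ol (OH cis to CH2OH) | OC[C@@]1(CC#C)[C@@H](O)CCC(C)(C)[C@H]1/C=C/C | intermediate
11 | 3-(benzyloxy)-3-oxopropanoic acid | OC(=O)CC(=O)OCc1ccccc1 | starting material
12 | benzyl malonate of the primary alcohol of 10, secondary OH free (formed in situ) | O=C(CC(=O)OCc1ccccc1)OC[C@@]1(CC#C)[C@@H](O)CCC(C)(C)[C@H]1/C=C/C | intermediate
13 | acetate of 12 (acetoxy malonate) | O=C(CC(=O)OCc1ccccc1)OC[C@@]1(CC#C)[C@@H](OC(C)=O)CCC(C)(C)[C@H]1/C=C/C | intermediate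
14 | benzyl 7-acetoxy-5-ethenyl-10,10-dimethyl-3-oxo-11-[(E)-prop-1-en-1-yl]-2-oxaspiro[5.5]undecane-4-carboxylate (epimers at C-8 and C-9, ring A centres defined) | C=CC1C(C(=O)OCc2ccccc2)C(=O)OC[C@]13[C@@H](OC(C)=O)CCC(C)(C)[C@H]3/C=C/C | intermediate
15 | benzyl 7-acetoxy-5,11-diformyl-10,10-dimethyl-3-oxo-2-oxaspiro[5.5]undecane-4-carboxylate (formed in situ) | O=CC1C(C(=O)OCc2ccccc2)C(=O)OC[C@]13[C@@H](OC(C)=O)CCC(C)(C)[C@H]3C=O | intermediate
16 | tricyclic hydroxy aldehyde: ring A trans-fused to the cyclopentane, lactone bridging C-8 and C-10; CO2Bn on C-8, CHO on C-9 syn to the lactone bridge, 6-OH anti to it, 1-OAc | O=C[C@@H]1[C@]2(C(=O)OCc3ccccc3)C(=O)OC[C@]14[C@@H](OC(C)=O)CCC(C)(C)[C@H]4[C@@H]2O | intermediate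
17 | C-6 triethylsilyl ether of 16 | O=C[C@@H]1[C@]2(C(=O)OCc3ccccc3)C(=O)OC[C@]14[C@@H](OC(C)=O)CCC(C)(C)[C@H]4[C@@H]2O[Si](CC)(CC)CC | intermediate
18 | bridgehead carboxylic acid from 17 | O=C[C@@H]1[C@]2(C(O)=O)C(=O)OC[C@]14[C@@H](OC(C)=O)CCC(C)(C)[C@H]4[C@@H]2O[Si](CC)(CC)CC | intermediate
19 | 1,3-dioxoisoindolin-2-yl ester of 18 | O=C[C@@H]1[C@]2(C(=O)ON3C(=O)c5ccccc5C3=O)C(=O)OC[C@]14[C@@H](OC(C)=O)CCC(C)(C)[C@H]4[C@@H]2O[Si](CC)(CC)CC | intermediate
20 | but-3-en-2-one | CC(=O)C=C | starting material
21 | formaldehyde | C=O | starting material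
22 | 3-(hydroxymethyl)but-3-en-2-one | CC(=O)C(=C)CO | intermediate
23 | 2-methylidene-3-oxobutyl acetate | CC(=O)OCC(=C)C(C)=O | intermediate
24 | enone aldehyde: 2-methylidene-3-oxobutyl group on C-8 in place of the carboxyl of 18 (formed in situ) | O=C[C@@H]1[C@]2(CC(=C)C(C)=O)C(=O)OC[C@]14[C@@H](OC(C)=O)CCC(C)(C)[C@H]4[C@@H]2O[Si](CC)(CC)CC | intermediate
25 | tetracyclic methyl ketone: target skeleton with equatorial 13-acetyl, equatorial 11-OH, 6-OSiEt3, 1-OAc | CC(=O)[C@@H]1C[C@H](O)[C@@H]2[C@]3(C1)C(=O)OC[C@]21[C@@H](OC(C)=O)CCC(C)(C)[C@H]1[C@@H]3O[Si](CC)(CC)CC | intermediate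
26 | 6,11-bis(triethylsilyl) ether of 25 | CC(=O)[C@@H]1C[C@H](O[Si](CC)(CC)CC)[C@@H]2[C@]3(C1)C(=O)OC[C@]21[C@@H](OC(C)=O)CCC(C)(C)[C@H]1[C@@H]3O[Si](CC)(CC)CC | intermediate
27 | enol triflate of 26 (1-(trifluoromethanesulfonyloxy)ethenyl group on C-13) | C=C(OS(=O)(=O)C(F)(F)F)[C@@H]1C[C@H](O[Si](CC)(CC)CC)[C@@H]2[C@]3(C1)C(=O)OC[C@]21[C@@H](OC(C)=O)CCC(C)(C)[C@H]1[C@@H]3O[Si](CC)(CC)CC | intermediate
28 | 6,11-bis(triethylsilyl) ether of the target | C=C(C(=O)OC)[C@@H]1C[C@H](O[Si](CC)(CC)CC)[C@@H]2[C@]3(C1)C(=O)OC[C@]21[C@@H](OC(C)=O)CCC(C)(C)[C@H]1[C@@H]3O[Si](CC)(CC)CC | intermediate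
29 | CNP0421185.1 | C=C(C(=O)OC)[C@@H]1C[C@H](O)[C@@H]2[C@]3(C1)C(=O)OC[C@]21[C@@H](OC(C)=O)CCC(C)(C)[C@H]1[C@@H]3O | target

**Step count and risks**

Total step count: 18. Longest linear sequence: 16 (steps 1–11 and 14–18; steps 12–13 make the C3 reagent).

Steps most likely to fail:

Step 14 (labelled). The bridgehead radical may be reduced to the carbanion and protonated before it adds to the acceptor, or excess acceptor may be reduced in the second stage and couple intermolecularly with the aldehyde. The fallback splits the event into two known reactions, setting out from 19 and returning at 25. First, a visible-light decarboxylative radical allylation (Ru(bpy)3(PF6)2, Hantzsch ester, i-Pr2NEt, 23, CH2Cl2, blue light) gives enone aldehyde 24, which is now isolated (no new compound, F0). Then a ketyl–olefin cyclization with SmI2, HMPA and t-BuOH in THF at −78 °C gives 25.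

Step 7. The malonate C–H may be too weakly acidic to intercept the π-allylrhodium species, the ester tether may disfavour the ring-closing conformation, and alkyne oligomerisation may compete. The fallback sets out from 13 and returns at 14. The alkyne is semi-hydrogenated (H2, Pd/CaCO3 poisoned with Pb(OAc)2, quinoline, EtOAc) to the allyl malonate F1. The lactone is then closed by palladium-catalysed intramolecular allylic C–H alkylation (Pd(OAc)2, 1,2-bis(phenylsulfinyl)ethane, 2,6-dimethyl-1,4-benzoquinone, 1,4-dioxane, 45 °C), which passes through a π-allyl intermediate of the same kind.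

Step 3. Conversion or facial selectivity may be poor because the β-carbon is neopentylic and the product β-keto ester can bind the catalyst. The fallback sets out from 5 and returns at 9. (E)-Prop-1-enylmagnesium bromide is added to 5 with catalytic CuI and Me3SiCl in THF at −78 °C to give racemic 7 (the unwanted enantiomer is ent-7 F2). The material is propargylated as in step 4, and the enantiomers are separated by preparative chromatography on a chiral stationary phase (the unwanted one is ent-9 F3).

Further compounds
F0 | step 14 | none | none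
F1 | step 7 | allyl malonate: benzyl malonate/acetate 13 with prop-2-en-1-yl in place of prop-2-yn-1-yl | O=C(CC(=O)OCc1ccccc1)OC[C@@]1(CC=C)[C@@H](OC(C)=O)CCC(C)(C)[C@H]1/C=C/C
F2 | step 3 | ent-7, methyl (1R,6R)-5,5-dimethyl-2-oxo-6-[(E)-prop-1-en-1-yl]cyclohexane-1-carboxylate | COC(=O)[C@H]1C(=O)CCC(C)(C)[C@@H]1/C=C/C
F3 | step 3 | ent-9, methyl (1S,6S)-5,5-dimethyl-2-oxo-6-[(E)-prop-1-en-1-yl]-1-(prop-2-yn-1-yl)cyclohexane-1-carboxylate | COC(=O)[C@]1(CC#C)C(=O)CCC(C)(C)[C@@H]1/C=C/C
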